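Ring C of the flavanone is cut at O1–C2 and C3–C4. O1, C8a, C4a and C4 are read as an oxa-diene, an ortho-quinone methide latent in phloroglucinol ring A. C2–C3 with ring B is read as a para-geranyloxystyrene. A single acid-catalysed three-component cycloaddition joins a bis-silylated phloroglucinaldehyde that keeps one free ortho-hydroxyl, trimethyl orthoformate and the styrene. It forms both bonds, closes ring C and sets C2, while C4 emerges as a methyl ether, one solvolysis and one alcohol oxidation below the ketone. A chiral BINOL-derived phosphoric acid decides the absolute configuration. Desilylation with an acidic fluoride source ends the route without opening ring C.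

Key step: step 3

Assumption: the sense of induction of the catalyst cannot be predicted with certainty. The two enantiomers of the acid are equally available; a first run shows which gives the (2S,4S) series.

Remark on protecting groups: ring A carries silyl ethers because the alternatives fail here. Hydrogenolysis would reduce the geranyl chain, strong acid would cleave the allylic aryl ether, and base would open ring C of the flavanone.

Step 1
Reactants: 1 2,4,6-trihydroxybenzaldehyde
Product: 2 2-hydroxy-4,6-bis(tert-butyldimethylsilyloxy)benzaldehyde
Conditions: TBSCl (2.1 equiv), imidazole (4.5 equiv), DMF, 0 °C to rt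
Reagents that add atoms: tert-butyldimethylsilyl chloride (TBSCl), CC(C)(C)[Si](C)(C)Cl
Why: Chemoselective O-silylation, in which the para-hydroxyl and one of the two equivalent ortho-hydroxyls react while the last ortho-hydroxyl is held in a hydrogen bond to the formyl oxygen, so that two equivalents of silyl chloride should stop at the bis-ether and keep the one phenol that becomes O1.

Step 2
Reactants: 3 4-acetoxystyrene; 4 geranyl bromide
Product: 6 4-(geranyloxy)styrene, via sodium 4-vinylphenolate 5 (not isolated)
Conditions: NaOMe (1.0 equiv, 25% in MeOH), DMF, BHT (trace), 0 °C, 30 min; then 4 (1.05 equiv), 0 °C to rt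
Reagents that add atoms: none
Why: Methoxide transesterification frees the phenolate without isolation of polymerisation-prone 4-vinylphenol, and the Williamson ether synthesis (SN2 at the primary allylic carbon in a dipolar aprotic medium) should give O-alkylation with the E-alkene of 4 unchanged.

Step 3
Reactants: 2 2-hydroxy-4,6-bis(tert-butyldimethylsilyloxy)benzaldehyde; 6 4-(geranyloxy)styrene; 7 trimethyl orthoformate
Product: 10 (2S,4S)-4'-O-geranyl-4-methoxy-5,7-bis(tert-butyldimethylsilyloxy)flavan (2,4-cis), via dimethyl acetal 8 (not isolated), via methoxy ortho-quinone methide 9 (not isolated)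
Conditions: TRIP [3,3'-bis(2,4,6-triisopropylphenyl)-1,1'-binaphthyl-2,2'-diyl hydrogen phosphate] (10 mol %, enantiomer giving the 2S,4S configuration), 7 (1.5 equiv), 6 (1.5 equiv), 5 Å MS, toluene, 0 °C to rt; any 2,4-trans isomer removed by chromatography
Reagents that add atoms: none
Why: Proposed new method: the phosphoric acid catalyses acetal formation from 2 and 7 (8) and then loss of methanol to the methoxy-substituted ortho-quinone methide 9, which stays bound to the chiral phosphate through a hydrogen bond or contact ion pair at O1, and the CH2 terminus of 6 (C3) adds to C4 while O1 closes onto the developing para-alkoxybenzylic cation at C2 in a concerted but strongly asynchronous inverse-electron-demand oxa-[4+2] cycloaddition. The closest known reaction types are this same salicylaldehyde/orthoformate/styrene chroman synthesis under achiral Brønsted or Lewis acids and the chiral phosphoric acid catalysed [4+2] cycloaddition of ortho-quinone methides from ortho-hydroxybenzyl alcohols with vinylarenes, and only their combination is new. Ring C is closed in the cycloaddition mode, four atoms (O1, C8a, C4a, C4) coming from 9 and two (C2, C3) from 6. C4 is set by the catalyst, whose 3,3'-aryl groups leave one face of the planar C4 terminus open, and C2 is set relative to C4 by the endo approach of ring B to the E-configured methide, which places aryl and methoxy cis and so turns (4S) into (2S). Regioselectivity (2-aryl, not 3-aryl) follows from the polarity of the partners, since only attack through the CH2 terminus gives a cation stabilised by the para-geranyloxy group. Chemoselectivity for the vinyl group over the two trisubstituted alkenes of the geranyl chain rests on the same donor effect, and an acid of this strength should neither ionise the allylic aryl ether, nor cleave aryl silyl ethers, nor start cationic polymerisation of 6.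

Step 4
Reactants: 10 (2S,4S)-4'-O-geranyl-4-methoxy-5,7-bis(tert-butyldimethylsilyloxy)flavan
Product: 11 (2S)-4'-O-geranyl-5,7-bis(tert-butyldimethylsilyloxy)flavan-4-ol (mixture of C4 epimers)
Conditions: PPTS (0.2 equiv), THF/H2O 4:1 (dilute), 35 °C
Reagents that add atoms: water, O
Why: SN1 solvolysis of a benzylic ether, in which C4 carries an aryl group oxygenated at both ortho positions and the para position and therefore ionises under an acid too weak to touch the C2–O1 bond, the aryl silyl ethers or the geranyl ether, the large excess of water captures the cation, C2 takes no part, and the epimer mixture at C4 does not matter because C4 becomes sp2 in step 5.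

Step 5
Reactants: 11 (2S)-4'-O-geranyl-5,7-bis(tert-butyldimethylsilyloxy)flavan-4-ol
Product: 12 (2S)-4'-O-geranyl-5,7-bis(tert-butyldimethylsilyloxy)flavanone
Conditions: Dess–Martin periodinane (1.3 equiv), pyridine (5 equiv), CH2Cl2, 0 °C to rt
Reagents that add atoms: none
Why: Dess–Martin oxidation of a secondary benzylic alcohol, buffered with pyridine so that the acetic acid released cannot ionise the carbinol, leaves the trisubstituted alkenes and silyl ethers alone, brings both C4 epimers to one ketone and offers no base strong enough to disturb C2.

Step 6
Reactants: 12 (2S)-4'-O-geranyl-5,7-bis(tert-butyldimethylsilyloxy)flavanone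
Product: 13 (2S)-4'-O-geranylnaringenin (target)
Conditions: KHF2 (4 equiv), MeOH/THF 3:1, rt; work-up with pH 5 buffer
Reagents that add atoms: none
Why: Fluoride-mediated cleavage of aryl silyl ethers with a mildly acidic fluoride source releases each phenol in its protonated form, so that enolisation and retro-oxa-Michael opening of ring C to the chalcone, the path by which flavanones racemise under base, should not start, and the geranyl ether is inert.

Compound list
1 | 2,4,6-trihydroxybenzaldehyde | O=Cc1c(O)cc(O)cc1O | starting material
2 | 2-hydroxy-4,6-bis(tert-butyldimethylsilyloxy)benzaldehyde | O=Cc1c(O)cc(O[Si](C)(C)C(C)(C)C)cc1O[Si](C)(C)C(C)(C)C | intermediate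
3 | 4-acetoxystyrene | CC(=O)Oc1ccc(C=C)cc1 | starting material
4 | geranyl bromide, (E) | CC(C)=CCC/C(C)=C/CBr | starting material
5 | sodium 4-vinylphenolate | [Na+].[O-]c1ccc(C=C)cc1 | intermediate
6 | 4-(geranyloxy)styrene, (E) | CC(C)=CCC/C(C)=C/COc1ccc(C=C)cc1 | intermediate
7 | trimethyl orthoformate | COC(OC)OC | starting material
8 | 2-(dimethoxymethyl)-3,5-bis(tert-butyldimethylsilyloxy)phenol | COC(OC)c1c(O)cc(O[Si](C)(C)C(C)(C)C)cc1O[Si](C)(C)C(C)(C)C | intermediate
9 | (E)-6-(methoxymethylidene)-3,5-bis(tert-butyldimethylsilyloxy)cyclohexa-2,4-dien-1-one (methoxy anti to the ring carbonyl) | CO/C=C1/C(=O)C=C(O[Si](C)(C)C(C)(C)C)C=C1O[Si](C)(C)C(C)(C)C | intermediate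
10 | (2S,4S)-4'-O-geranyl-4-methoxy-5,7-bis(tert-butyldimethylsilyloxy)flavan (2,4-cis) | CC(C)=CCC/C(C)=C/COc1ccc([C@@H]2C[C@H](OC)c3c(O[Si](C)(C)C(C)(C)C)cc(O[Si](C)(C)C(C)(C)C)cc3O2)cc1 | intermediate
11 | (2S)-4'-O-geranyl-5,7-bis(tert-butyldimethylsilyloxy)flavan-4-ol (C4 epimers, C4 left unmarked) | CC(C)=CCC/C(C)=C/COc1ccc([C@@H]2CC(O)c3c(O[Si](C)(C)C(C)(C)C)cc(O[Si](C)(C)C(C)(C)C)cc3O2)cc1 | intermediate
12 | (2S)-4'-O-geranyl-5,7-bis(tert-butyldimethylsilyloxy)flavanone | CC(C)=CCC/C(C)=C/COc1ccc([C@@H]2CC(=O)c3c(O[Si](C)(C)C(C)(C)C)cc(O[Si](C)(C)C(C)(C)C)cc3O2)cc1 | intermediate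
13 | (2S)-4'-O-geranylnaringenin, (2S)-5,7-dihydroxy-2-[4-[(2E)-3,7-dimethylocta-2,6-dienyloxy]phenyl]chroman-4-one | CC(C)=CCC/C(C)=C/COc1ccc([C@@H]2CC(=O)c3c(O)cc(O)cc3O2)cc1 | target

Total step count: 6.
Longest linear sequence: 5 steps (steps 1, 3, 4, 5, 6 from 1; equally steps 2, 3, 4, 5, 6 from 3).

Steps most likely to fail

**Step 3 (the labelled step).** Four things may go wrong.
- Facial discrimination may be weak, because the styrene offers the catalyst no hydrogen-bond handle and all control must come from the ion pair at O1.
- The reaction may leak through the exo mode or through the Z-methide, helped by the bulky silyloxy group next to C4. Good control at C4 would then become the wrong configuration at C2, which is why the 2,4-trans isomer is removed before C4 is erased.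
- Turnover may be slow, since the methide is strongly donor-stabilised.
- The acid may oligomerise the styrene.

The fallback uses known chemistry only. It sets out from 2, 6 and 7 and returns at 12.
- The three-component reaction is run with an achiral acid of proven use in this reaction type (p-TsOH, 5 mol %, CH2Cl2, 0 °C). It passes through 8 and 9 and should give the racemic cis-4-methoxyflavan F1.
- The conditions of steps 4 and 5 then lead to the racemic flavan-4-ol F2 and the racemic flavanone F3.
- F3 is resolved kinetically by Noyori–Ikariya asymmetric transfer hydrogenation (Cp*RhCl[(R,R)-TsDPEN], 1 mol %, HCO2H/Et3N 5:2, EtOAc, rt, stopped near half conversion). This type of resolution is established for racemic flavanones.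
- From the usual sense of these catalysts on aryl ketones, the (2R)-ketone should be reduced to the (2R,4R)-flavan-4-ol F4. The (2S)-ketone 12 should stay behind and be separated by chromatography.

**Step 4.** The C4 cation may escape capture by water. It can lose a proton from C3 (elimination), undergo Friedel–Crafts capture by ring A of a second molecule (oligomerisation of the proanthocyanidin kind), or lose the 7-O-silyl group from the quinone-methide-like cation.

The fallback sets out from 10 and returns at 12, bypassing 11 and step 5. It replaces solvolysis by oxidative cleavage of the benzylic methyl ether with DDQ (1.2 equiv, CH2Cl2/pH 7 buffer, 0 °C). The mechanism is that of para-methoxybenzyl ether removal and of the known DDQ oxidation of flavans at C4.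
- Hydride is taken from C4–H. This is the most hydridic C–H bond because it is flanked by the methoxy oxygen and the trioxygenated ring A, so it should react ahead of C2–H and the allylic OCH2.
- Water adds to the oxocarbenium ion to give the C4 hemiketal F5, which loses methanol to give 12.

**Step 6.** The C2 configuration may be partly lost through reversible opening of ring C (enolisation, retro-oxa-Michael, re-closure) once free phenols are present, either in the reaction or on work-up.

The fallback repairs the damage instead of preventing it. It sets out from 13 of lowered enantiopurity and returns at 13. Preparative HPLC on a polysaccharide chiral phase (amylose tris(3,5-dimethylphenylcarbamate), eluent acidified with 0.1% AcOH), a separation type well established for naringenin-type flavanones, removes (2R)-4'-O-geranylnaringenin F6.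

Further compounds
F1 | step 3 | (±)-2,4-cis-4'-O-geranyl-4-methoxy-5,7-bis(tert-butyldimethylsilyloxy)flavan (racemate, ring stereocentres left unmarked) | CC(C)=CCC/C(C)=C/COc1ccc(C2CC(OC)c3c(O[Si](C)(C)C(C)(C)C)cc(O[Si](C)(C)C(C)(C)C)cc3O2)cc1
F2 | step 3 | (±)-4'-O-geranyl-5,7-bis(tert-butyldimethylsilyloxy)flavan-4-ol (racemate, ring stereocentres left unmarked) | CC(C)=CCC/C(C)=C/COc1ccc(C2CC(O)c3c(O[Si](C)(C)C(C)(C)C)cc(O[Si](C)(C)C(C)(C)C)cc3O2)cc1
F3 | step 3 | (±)-4'-O-geranyl-5,7-bis(tert-butyldimethylsilyloxy)flavanone (racemate, C2 left unmarked) | CC(C)=CCC/C(C)=C/COc1ccc(C2CC(=O)c3c(O[Si](C)(C)C(C)(C)C)cc(O[Si](C)(C)C(C)(C)C)cc3O2)cc1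
F4 | step 3 | (2R,4R)-4'-O-geranyl-5,7-bis(tert-butyldimethylsilyloxy)flavan-4-ol (2,4-cis) | CC(C)=CCC/C(C)=C/COc1ccc([C@H]2C[C@@H](O)c3c(O[Si](C)(C)C(C)(C)C)cc(O[Si](C)(C)C(C)(C)C)cc3O2)cc1
F5 | step 4 | (2S)-4'-O-geranyl-4-hydroxy-4-methoxy-5,7-bis(tert-butyldimethylsilyloxy)flavan (hemiketal, C4 left unmarked) | CC(C)=CCC/C(C)=C/COc1ccc([C@@H]2CC(O)(OC)c3c(O[Si](C)(C)C(C)(C)C)cc(O[Si](C)(C)C(C)(C)C)cc3O2)cc1
F6 | step 6 | (2R)-4'-O-geranylnaringenin | CC(C)=CCC/C(C)=C/COc1ccc([C@H]2CC(=O)c3c(O)cc(O)cc3O2)cc1
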